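- Chemist on this series, I began from the bench rule for a partner in excess: call the reaction pseudo-first-order, and expect percent curves that do not depend on the charge.

the same everywhere: free catalyst 13 µM
- blue: starting material 2.9 mM; coupling partner 56 mM; run made earlier
- amber: starting material 8.9 mM; coupling partner 56 mM; run made earlier
- red: starting material 16 mM; coupling partner 56 mM; run made earlier
- north: starting material 4.0 mM; coupling partner 56.0 mM; time 8.0 min
- south: starting material 6.0 mM; coupling partner 56.0 mM; time 8.0 min
- west: starting material 10 mM; coupling partner 56.0 mM; time 8.0 min
- east: starting material 15 mM; coupling partner 56.0 mM; time 8.0 min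
- south-east: starting material 20 mM; coupling partner 56.0 mM; time 8.0 min

| run | time / min | target / % | isomer of the product / % |
|---|---|---|---|
| blue | 0.417 | 36.6 | 22.6 |
| blue | 0.833 | 40.2 | 29.5 |
| blue | 1.50 | 40.4 | 34.6 |
| blue | 3.00 | 30.6 | 37.3 |
| blue | 6.00 | 23.0 | 36.4 |
| amber | 1.00 | 39.8 | 32.3 |
| amber | 2.50 | 31.2 | 35.9 |
| amber | 3.00 | 27.9 | 36.7 |
| amber | 5.00 | 23.7 | 35.3 |
| amber | 6.00 | 23.1 | 36.1 |
| red | 0.417 | 33.4 | 20.9 |
| red | 0.833 | 36.8 | 29.5 |
| red | 1.50 | 35.5 | 33.3 |
| red | 3.00 | 30.7 | 36.8 |
| red | 6.00 | 21.5 | 37.0 |

(standard deviation of a reading: 1 percentage point)

- "hardly changes" means that all values lie within two and a half points (for a concentration: within two and a half percent of the largest)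

1. share of target in all that became target or isomer of the product for north, south, west, east, south-east, in this order
2. the shape of the row from first to last (falls, then rises / rises, then falls / rises all the way / falls all the way / hardly changes)

- The earlier runs bore the rule out, as readings: at 3.00 min target read 30.6%, 27.9% and 30.7% in blue, amber and red.
- I looked for its border with one ratio, the load, which is starting material charged over coupling partner charged: 0.357 in south-east, 0.0714 in north, 0.286 in red and 0.0518 in blue.
- South-east stood past the measured range, its load being 1.25 times red's, so there I was extrapolating, whereas north lay inside.
- I treated the load as a correction to the excess: taking one partner per product, load times the share of charge found as target and isomer gives the fraction of partner the coupling has used. At 6.00 min that was 16.7% in red and 3.08% in blue.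
- That difference in partner went with a small difference in share, which read 38.7% in blue and 36.8% in red, with the scatter of the readings on both.
- The asked row spans 1.22 times the load gap between red and blue, so I scaled the read difference and got a spread of about 2.4 percentage points, just inside the margin. I therefore committed to a row that hardly changes; this reckoning of mine gave a spread and no level.
- The forecast was a separate reckoning, which put a level on each flask and gave 34%, 34%, 34%, 34% and 34%, shape hardly changes, on this ground: “So everything behaves as pseudo-first-order, with no concentration effect on selectivity.”
- The flasks gave 37.7%, 37.8%, 37.9%, 38.0% and 38.1%, shape hardly changes, a rise of 0.4 points from north to south-east.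

    2 coupling partner → self-condensation product (k = 0.0600 /M/s)
    2 free catalyst → spent catalyst (k = 5500 /M/s)
    starting material + coupling partner ⇌ isomer of the product (K = 51.0 /M, k = 0.290 /M/s)
    starting material + coupling partner ⇌ target (K = 33.0 /M, k = 0.550 /M/s)
    target + free catalyst ⇌ isomer of the product + free catalyst, rate k5*[free catalyst]*[target] forward; the back reaction follows from the equilibrium constant (k = 110 /M/s)

- In south-east by 4.00 min partner stood at 34.5% of its charge, self-condensation product holding 43.1% of that charge and the two products 22.4%, with target at 26.0% and isomer at 36.7%; from there to 8.00 min both products fell to 20.9% and 33.9% while starting material climbed from 37.3% to 45.2%. At that time south-east's load times its products puts 19.6% of the partner charged in them and self-condensation product holds 56.4%, while north, with partner also at 23.9%, has 3.94% and 72.2%.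

The runs were generated by integration on assumed constants; scatter was added.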